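The ratio of fresh carrier to spent carrier in this flask can be frozen at a chosen conversion, and a second ratio built from the same numbers tells how far the flask is from stopping.

    spent carrier + salt in the second phase ⇌ fresh carrier + spent salt in the second phase (K1 = 1.8, k1 = 110 M⁻¹ h⁻¹)
    substrate + fresh carrier ⇌ target + spent carrier (K2 = 0.49, k2 = 140 M⁻¹ h⁻¹)

substrate 0.070 M; salt in the second phase 1.10 equiv; spent carrier 1 mol%; volume of the second phase over the first 1.0

- the form that holds most of the catalyst when 50% of the substrate are converted (fresh carrier / spent carrier)
- its share of the catalyst then
- apparent order in spent carrier when 50% of the substrate are converted (percent change of the rate of making target for one percent more spent carrier charged)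
- factor on the rate of making target when 50% of the substrate are converted if salt in the second phase is charged twice over

- in the second phase: salt in the second phase, spent salt in the second phase; everything else is in the first
- charges count per volume of the first phase; a concentration in a rate is the amount of a species over the volume of its own phase; every rate counts per litre of the first phase
- charge of substrate (flask): 0.070 M

The second phase has 1.0 times the volume of the first, so the charges read directly as concentrations. The catalyst is 7.00 × 10⁻⁴ M. At 50% conversion [substrate] is 0.0350 M and [target] is 0.0350 M. Each fresh carrier has also taken up salt from the second phase, so a first pass of the table below, giving [fresh carrier] as 4.73 × 10⁻⁴ M, puts [spent salt in the second phase] at 0.0355 M and [salt in the second phase] at 0.0415 M. My own reckoning then lists the pseudo-first-order exits from each carrier form: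

| leaves by | first step | second step | sum |
|---|---|---|---|
| spent carrier | 4.57 h⁻¹ | 10.0 h⁻¹ | 14.6 h⁻¹ |
| fresh carrier | 2.17 h⁻¹ | 4.90 h⁻¹ | 7.07 h⁻¹ |

A carrier changes form within about 2.77 min, while the substrate moves on a scale of 10.2 h, so each form is made as fast as it leaves.

The sums then give the split. Spent carrier leaves faster than fresh carrier, so fresh carrier is the resting state, with 67.3% of the catalyst.

The diagonals give the second ratio. The drive is the product of the two forward exits over the product of the two backward exits, which equals 0.882 times [substrate][salt in the second phase]/([target][spent salt in the second phase]). The flask stops where it reads one, and here it reads 1.03. With each form made as fast as it leaves, the rate of making target is the catalyst times the difference of the diagonals over the sum of the four exits, which gives 2.28 × 10⁻⁵ M h⁻¹.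

The forecast names fresh carrier at 67.3% (65% to 70%), an order of 0.24 (0.18 to 0.3) and a factor of 43 (38 to 48), on the ground that “the net rate is a small difference of large terms”.

The simulation reaches that conversion at 60.0 h with fresh carrier at 67.3%, an order of 0.23 and a rate of 2.28 × 10⁻⁵ M h⁻¹. After 250 h the flask still holds 49.6% of its substrate. With 2.20 equiv of salt in the second phase and the other concentrations held, [salt in the second phase] becomes 0.119 M and the drive at that conversion reckons to 2.95, against 1.03 in the flask as charged. The simulated rate stands higher by a factor of 42.9.

(The numbers of this flask stand for no real mixture; the result is computed.)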